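Its constants stand for no real mixture, and the outcome is calculated.

Millimolar per second is the unit for this problem: treat each flask as a flow from solid E through L and J into Q.

    E ⇌ L, rate k1*(cs1 - [L]) while solid is left; crystals form when [L] > cs1 (cs1 = 2.4 mM, k1 = 0.337 s⁻¹)
    G + Q ⇌ G.Q (K2 = 37.6 M⁻¹, k2 = 6.93 M⁻¹ s⁻¹, Ea2 = 36.0 kJ mol⁻¹, ΔH2 = −90.0 kJ mol⁻¹)
    X ⇌ D, rate k3*(csat - [D]) (k3 = 0.0449 s⁻¹, csat = 2.7 mM)
    L + G → G + J (k4 = 4510 M⁻¹ s⁻¹, Ea4 = 34.0 kJ mol⁻¹)
    D + G + J → G + Q (k5 = 89400 M⁻² s⁻¹, Ea5 = 18.0 kJ mol⁻¹)
    (constants at 35 °C)

| flask | E | X | G | temperature | time |
|---|---|---|---|---|---|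
| east | 0.010 M | 2.7 mM (held) | 50 µM | 60 °C | 1.0 min |
| north-east | 0.010 M | 2.7 mM (held) | 50 µM | 35 °C | 1.0 min |
| north-west | 0.010 M | 2.7 mM (held) | 50 µM | 10 °C | 1.0 min |

- for Q the G.Q is counted in
- as a solid, counted per litre of solution: E
- at the start none of D is dissolved
- at 35 °C the constants are as listed, elsewhere as the activation energies and enthalpies make them
- at the start none of E is in solution
- what has only dissolved of E counts as not reacted

* the best flask by amount of Q, in percent of the E charged; "all alike" if 1.5 percentage points covers them all (east / north-east / north-west / all alike)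
* amount of Q at the end, in percent of the E charged, east
* amount of Q at the end, in percent of the E charged, north-east
* amount of Q at the end, in percent of the E charged, north-west

Start with the flow into J. Dissolving and the capture of L by G run in series, so you add their times. In north-west these are 2.97 s and 14.3 s. The feed, the steady flow of L into J while solid is left, is the solubility divided by that sum: 0.139 mM s⁻¹ in north-west. It is 0.324 mM s⁻¹ in north-east and 0.521 mM s⁻¹ in east. The charge of E does not enter it. Dividing the charge by the feed gives pass times of 19.2 s in east, 30.8 s in north-east and 72.0 s in north-west.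

But fast J is not yet Q, since Q also needs D. The transfer coefficient has no activation energy, so it stays 0.0449 s⁻¹. At full [J], the pseudo-first-order constant with which D is used, k[G][J], is 0.0757 s⁻¹ in east, 0.0447 s⁻¹ in north-east and 0.0240 s⁻¹ in north-west. In north-east the two are nearly equal, so you cannot drop either, and you add their times as before. The flows of D come to 0.0761 mM s⁻¹ in east, 0.0605 mM s⁻¹ in north-east and 0.0423 mM s⁻¹ in north-west.

J must first climb, and a linear climb costs half the pass time. That gives 38.4% in east and 27.0% in north-east. In north-west, on this reckoning, J is still climbing at the end, so you take the triangle instead: 10.6%.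

The objection is that making Q uses up J, so [J] does not stay at the charge. Lowering it by half of each estimate gives 35.2% in east, 25.0% in north-east and 10.2% in north-west.

A second objection is that G.Q withdraws G. In north-east the bound-to-free ratio at equilibrium is 0.101 with my first figure for Q at the end. In north-west the equilibrium constant of binding is 836 M⁻¹, but at that same kind of figure binding needs 472 s, longer than the run. So I commit to east.

The forecast says east, with 33.5%, 23% and 9.5%, on the ground that “the warm flasks get longer at the D-transfer-limited rate”. My first figures stand above it , with the same order.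

The simulation gives east, with 33.4%, 23.1% and 9.53%. North-west converts 79.4% of its E by the end, and the feed over the full time gives 83.3%.

Now take north-west with 0.025 M of E. The feed stays 0.139 mM s⁻¹, so you expect it to pass 33.3% of this larger charge, and if [Q] stays as in north-west, that is 3.81% of this charge. The computed flask holds 27.9% as J and 3.81% as Q.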